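Start with an easy division. Define the poison share w as the impurity charged over the catalyst charged as precatalyst: this flask has 0.380, Friday's run 0.190 and Tuesday's run 0.750. Work in logarithms: the flask's share is twice Friday's, and Tuesday's is twice the flask's, so on a logarithmic scale the flask lies midway between the runs.

the same everywhere: starting material 20 mM; precatalyst 0.1 mol%

| flask | second substrate | impurity | remark |
|---|---|---|---|
| Friday's | 0.50 equiv | 3.8 µM | run made earlier |
| Tuesday's | 0.50 equiv | 15 µM | run made earlier |
| flask | 0.500 equiv | 7.6 µM |  |

| run | time / h | target / % | starting material / % |
|---|---|---|---|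
| Friday's | 0.500 | 4.1 | 96.8 |
| Friday's | 1.50 | 18.4 | 82.0 |
| Friday's | 3.00 | 59.8 | 40.7 |
| Friday's | 5.00 | 93.9 | 6.6 |
| Friday's | 6.00 | 97.8 | 0.7 |
| Tuesday's | 0.500 | 2.0 | 98.3 |
| Tuesday's | 1.50 | 2.8 | 96.5 |
| Tuesday's | 3.00 | 10.4 | 92.3 |
| Tuesday's | 5.00 | 20.1 | 80.1 |
| Tuesday's | 6.00 | 30.3 | 69.8 |

(scatter of a reading: 1 percentage point)

- factor on the rate of making target when 10% of the starting material are converted if precatalyst is charged twice over
- factor on the rate when 10% of the starting material are converted if precatalyst is charged at 1 mol% instead

- steps that have been proposed: catalyst intermediate B -> free catalyst + second product; catalyst intermediate A -> free catalyst + target; second substrate + free catalyst <-> catalyst intermediate B; precatalyst -> free catalyst; free catalyst + impurity -> spent catalyst; starting material + free catalyst <-> catalyst intermediate A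
- no earlier run changes the charge of precatalyst; that part of a forecast is a guess

Turn the impurity first. Near 10% conversion, Friday's run loses starting material at a read 0.148 h⁻¹ and Tuesday's at 0.0610 h⁻¹. Take their geometric mean as my figure for the flask, 0.0950 h⁻¹.

Turn the precatalyst next. Twice the charge brings the flask to w = 0.190, Friday's share, with both the catalyst charged and the impurity at twice Friday's amounts. Friday's first readings show the negative logarithm of the starting material left growing as time to the power p, read as 1.65. Assume, then, that m times the catalyst at one share raises the rate at fixed conversion by m to the power one over p. Scaling Friday's rate so and dividing by my figure for the flask gives me 2.37 for twice the charge. At 1 mol% the same rule gives 6.31, though the share there, 0.0380, is lower than Friday's.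

The forecast says 1.9 for twice the charge and 5.5 for 1 mol%, both lower than mine, and holds that “The factors are well below proportional because activation is still incomplete”.

The flask gives 1.94 for twice the charge and 6.17 for 1 mol%, so the forecast stands within its margins, while my factor for twice the charge came out higher.

    catalyst intermediate B → free catalyst + second product (k = 0.00930 s⁻¹)
    catalyst intermediate A → free catalyst + target (k = 0.750 s⁻¹)
    second substrate + free catalyst ⇌ catalyst intermediate B (K = 170 M⁻¹, k = 2.80 M⁻¹ s⁻¹)
    precatalyst → free catalyst (k = 9.70 × 10⁻⁵ s⁻¹)
    free catalyst + impurity → spent catalyst (k = 970 M⁻¹ s⁻¹)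
    starting material + free catalyst ⇌ catalyst intermediate A (K = 2400 M⁻¹, k = 55.0 M⁻¹ s⁻¹)

In this flask, free catalyst falls to impurity with a pseudo-first-order constant of 27 h⁻¹ per free catalyst, with impurity as charged, which is 76.0 times the constant of 0.349 h⁻¹ per precatalyst with which precatalyst releases free catalyst. With w at 0.380 in this flask, spent catalyst stands at 38.0% of the catalyst charged after 4.00 h and still at 38.0% after 80.0 h.

The data are calculated for substances that don't exist; the scatter is artificial.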